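I started with an easy step: percents of different charges don't compare, so I turned the late readings into mM/h.

| flask | substrate | gas | precatalyst | remark | time |
|---|---|---|---|---|---|
| teal | 0.50 M | 52 mM (held) | 1.8 mol% | run made earlier |  |
| violet | 0.50 M | 52 mM (held) | 17 mol% | run made earlier |  |
| ochre | 0.34 M | 52 mM (held) | 4.8 mol% | run made earlier |  |
| Thursday's | 0.30 M | 52 mM (held) | 1.5 mol% |  | 20 h |
| Saturday's | 0.15 M | 52 mM (held) | 15 mol% |  | 20 h |
| Monday's | 1.5 M | 52 mM (held) | 1.5 mol% |  | 20 h |
| Friday's | 0.50 M | 52 mM (held) | 4.8 mol% |  | 20 h |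

| run | time / h | product / % |
|---|---|---|
| teal | 1.00 | 0.1 |
| teal | 2.00 | 0 |
| teal | 3.00 | 1.3 |
| teal | 5.00 | 3.5 |
| teal | 8.00 | 7.5 |
| teal | 15.0 | 18.6 |
| violet | 1.00 | 0.8 |
| violet | 2.50 | 3.9 |
| violet | 5.00 | 10.3 |
| violet | 8.00 | 16.9 |
| violet | 10.0 | 21.3 |
| violet | 15.0 | 34.3 |
| ochre | 3.00 | 2.4 |
| ochre | 6.00 | 9.3 |
| ochre | 8.00 | 14.7 |
| ochre | 12.0 | 25.7 |
| ochre | 15.0 | 33.6 |

(each reading ± 0.3 percentage points)

- what was read earlier has a scatter of 0.3 percentage points, one standard deviation
- at the start none of the gas is in solution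
- a reading or a percentage of product counts all its forms, free or not

- the flasks put in order of amount of product, in percent of the substrate charged, best first, at 20 h (Thursday's / Saturday's / Monday's / Friday's)
- the amount of product, in percent of the substrate charged of the flask you put first, at 20 h
- the amount of product, in percent of the substrate charged of the flask you put last, at 20 h

Teal, at [precatalyst] 9.00 mM, ended at 7.93 mM h⁻¹. Violet, at 85.0 mM, ended at 13.0 mM h⁻¹. Both held 0.50 M substrate under a gas saturation of 52 mM. So the rate grew, but far less than [precatalyst] did. I solved both ends and joined them like resistances in series: the inverse rate is the inverse ceiling plus b/[precatalyst].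

b = 0.495 h

ceiling = 14.1 mM h⁻¹

I called this, read off two scattered late rates, the gas ceiling: the rate the line approaches as [precatalyst] grows, at this gas saturation. I read it, at high [precatalyst], as gas uptake acting as the rate-limiting step.

Teal still read 0% at 2.00 h, so I took that as the lag. Charge over joined rate then gave emptying times, which I set with the lag and the clock on one ladder, shortest first:

Lag: 2.00 h

Saturday's: 14.0 h

Clock: 20 h

Friday's: 45.9 h

Thursday's: 54.3 h

Monday's: 140 h

On this line the reckoned emptying of Saturday's fell inside the clock. On the same line Friday's came to 39.2%, Thursday's to 33.1% and Monday's to 12.9% of their charges. But ochre, on a thinner charge, read a late rate of 8.95 mM h⁻¹ against the line's 9.86 mM h⁻¹, so I trusted Saturday's place in the order more than its full charge.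

The forecast gave Saturday's > Friday's > Thursday's > Monday's, with top 92% and low 12%, on “a gas-transfer ceiling”. Its order was mine, and its top stopped short of my full charge.

The flasks gave Saturday's > Friday's > Thursday's > Monday's: 79.5%, 38.2%, 24.2% and 13.9%.

    substrate + free catalyst ⇌ catalyst intermediate A (K = 1.63 M⁻¹, k = 343 M⁻¹ h⁻¹)
    partner + catalyst intermediate A ⇌ catalyst intermediate B (K = 82.7 M⁻¹, k = 449 M⁻¹ h⁻¹)
    catalyst intermediate B → free catalyst + product (k = 3.25 h⁻¹)
    gas ⇌ partner, rate k4*(csat - [partner]) (kL = 0.241 h⁻¹)
    precatalyst → free catalyst (k = 0.213 h⁻¹)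
    crystals ⇌ product, rate k6*(cs6 - [product]) while solid is left; crystals form when [product] > cs6 (solubility = 0.0790 M, k = 10.7 h⁻¹)

Counted from my lag, Monday's averaged 11.6 mM h⁻¹ and Friday's 10.6 mM h⁻¹, both under the ceiling. Saturday's averaged 6.62 mM h⁻¹, about half of it. Saturday's went from 38.9% product at 10.0 h to 79.5% at 20.0 h, with 19.0% substrate left, and free catalyst rose from 68.4% to 88.5% of the catalyst charged. At 20.0 h Monday's, with the same [precatalyst] charged, held 27.1% as free catalyst.

The earlier runs and the new flask are simulated for substances that don't exist.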